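**Retrosynthetic overview**

- The strategy rests on ring C being a 3-oxygenated 4-pyranone. The O1–C2 bond and the C3–O bond sit on adjacent carbons, which are the β- and α-carbons of a chalcone double bond.
- Both bonds are cut together (Algar–Flynn–Oyamada) to give 2'-hydroxychalcone 14. The Cα=Cβ bond is then cut (Claisen–Schmidt) to give acetophenone 9 and aldehyde 13.
- Ring A ketone 9 comes from 3,5-dimethoxyphenol by two MOM-directed ortho-lithiations (methyl, then acetyl). Ring B aldehyde 13 comes from methyl 3,5-dihydroxy-4-methoxybenzoate by benzylation, reduction and oxidation.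
- Rings A and B are bought; ring C is the only ring formed (step 9). The endgame is 3-O-methylation, then BCl3 cleavage of the two benzyl ethers and the chelated 5-O-methyl group.

Key step: step 9

Remark: the target has no stereocentre. Intermediate 15 and the fallback epoxide are racemic and their SMILES show one enantiomer of the stated relative configuration; adduct 7 is racemic and drawn without configuration.

**Route**

Step 1
Reactants: 1 3,5-dimethoxyphenol
Product: 2 1,3-dimethoxy-5-(methoxymethoxy)benzene
Conditions: NaH, DMF, 0 °C; MOMCl, 0 °C to rt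
Reagents that add atoms: chloromethyl methyl ether (MOMCl), COCCl
Why: Williamson-type O-alkylation of the sodium phenoxide by the reactive α-chloro ether should give the MOM acetal, which protects the phenol and is the strongest directing group for the lithiations that follow.

Step 2
Reactants: 2 1,3-dimethoxy-5-(methoxymethoxy)benzene
Product: 4 1,5-dimethoxy-3-(methoxymethoxy)-2-methylbenzene, via aryllithium 3 (not isolated)
Conditions: n-BuLi, THF, 0 °C; MeI, −78 °C to rt
Reagents that add atoms: iodomethane, CI
Why: Directed ortho-metalation, in which the chelating MOM ether steers n-BuLi to one of the two equivalent positions flanked by OMOM and OMe in preference to the position between the two methoxy groups, and the aryllithium is then C-methylated by MeI.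

Step 3
Reactants: 4 1,5-dimethoxy-3-(methoxymethoxy)-2-methylbenzene; 5 N-methoxy-N-methylacetamide
Product: 8 1-[4,6-dimethoxy-2-(methoxymethoxy)-3-methylphenyl]ethan-1-one, via aryllithium 6 (not isolated), via tetrahedral lithium adduct 7 (not isolated)
Conditions: n-BuLi, THF, 0 °C; 5, −78 to 0 °C; then H2O
Reagents that add atoms: none
Why: A second directed ortho-metalation should occur at the one remaining position between OMOM and OMe, and the Weinreb ketone synthesis stops at the chelated tetrahedral adduct, so that only the methyl ketone is released on quenching.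

Step 4
Reactants: 8 1-[4,6-dimethoxy-2-(methoxymethoxy)-3-methylphenyl]ethan-1-one
Product: 9 1-(2-hydroxy-4,6-dimethoxy-3-methylphenyl)ethan-1-one
Conditions: HCl (cat.), MeOH, 50 °C
Reagents that add atoms: none
Why: Acid-catalysed acetal exchange with methanol removes the MOM group (made easier by the hydrogen bond of the freed phenol to the ortho carbonyl), while the aryl methyl ethers are inert.

Step 5
Reactants: 10 methyl 3,5-dihydroxy-4-methoxybenzoate
Product: 11 methyl 3,5-bis(benzyloxy)-4-methoxybenzoate
Conditions: BnBr, K2CO3, DMF, 60 °C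
Reagents that add atoms: benzyl bromide, BrCc1ccccc1
Why: Williamson etherification of both phenols with a reactive benzylic halide; the methyl ester and methyl ether are untouched by K2CO3.

Step 6
Reactants: 11 methyl 3,5-bis(benzyloxy)-4-methoxybenzoate
Product: 12 [3,5-bis(benzyloxy)-4-methoxyphenyl]methanol
Conditions: LiAlH4, THF, 0 °C; then H2O
Reagents that add atoms: none
Why: Hydride reduction of the ester to the primary alcohol; benzyl and methyl aryl ethers are stable to LiAlH4.

Step 7
Reactants: 12 [3,5-bis(benzyloxy)-4-methoxyphenyl]methanol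
Product: 13 3,5-bis(benzyloxy)-4-methoxybenzaldehyde
Conditions: activated MnO2, CH2Cl2, rt
Reagents that add atoms: none
Why: Heterogeneous MnO2 oxidation is selective for benzylic alcohols and stops at the aldehyde.

Step 8
Reactants: 9 1-(2-hydroxy-4,6-dimethoxy-3-methylphenyl)ethan-1-one; 13 3,5-bis(benzyloxy)-4-methoxybenzaldehyde
Product: 14 (E)-3-[3,5-bis(benzyloxy)-4-methoxyphenyl]-1-(2-hydroxy-4,6-dimethoxy-3-methylphenyl)prop-2-en-1-one
Conditions: KOH (50% aq.), EtOH, 0 °C to rt; then HCl (aq.)
Reagents that add atoms: none
Why: Claisen–Schmidt condensation, in which the methyl ketone enolate adds to the non-enolisable aldehyde and E1cB dehydration gives the thermodynamically preferred E-enone.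

Step 9
Reactants: 14 (E)-3-[3,5-bis(benzyloxy)-4-methoxyphenyl]-1-(2-hydroxy-4,6-dimethoxy-3-methylphenyl)prop-2-en-1-one
Product: 16 2-[3,5-bis(benzyloxy)-4-methoxyphenyl]-3-hydroxy-5,7-dimethoxy-8-methylchromen-4-one, via trans-dihydroflavonol 15 (not isolated)
Conditions: H2O2 (30% aq.), NaOH (aq.), MeOH–THF, 0 °C to rt; then HCl (aq.)
Reagents that add atoms: hydrogen peroxide, OO
Why: The 2'-phenoxide of 14 adds to the benzylic β-carbon while the α-carbon is oxygenated by hydrogen peroxide (the developing enolate attacks H2O2 directly, or a Weitz–Scheffer epoxide forms first and is opened by the phenoxide at its benzylic carbon), so O1–C2 and C3–OH are made in one operation to give trans-dihydroflavonol 15, which the excess alkaline peroxide then dehydrogenates through its enolate to flavonol 16. The closest known reaction type is the Algar–Flynn–Oyamada conversion of 2'-hydroxy-4',6'-dialkoxychalcones into 3-hydroxyflavones. Ring C closes in the 6-endo mode (6-endo-trig oxa-Michael addition, or 6-endo-tet opening of the epoxide at the benzylic carbon). The two stereocentres of 15 (C2 and C3) should arise as the racemic trans pair under thermodynamic control and are both erased when the pyranone is aromatised, so the step leaves no stereocentre. The selectivity needed is 6-endo attack at Cβ instead of 5-exo attack at Cα, which would lead to the aurone and is encouraged by the 6'-methoxy group; the para-methoxy donor of ring B (only partly effective, because it is flanked by two benzyloxy groups) and, above all, the low starting temperature favour attack at the benzylic carbon. Regiochemistry in ring A is not at issue, because the only free hydroxyl of 14 is the one next to the methyl-bearing carbon, so only the 8-methyl chromone can form.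

Step 10
Reactants: 16 2-[3,5-bis(benzyloxy)-4-methoxyphenyl]-3-hydroxy-5,7-dimethoxy-8-methylchromen-4-one
Product: 17 2-[3,5-bis(benzyloxy)-4-methoxyphenyl]-3,5,7-trimethoxy-8-methylchromen-4-one
Conditions: MeI, K2CO3, acetone, reflux
Reagents that add atoms: iodomethane, CI
Why: Williamson O-methylation of the only free hydroxyl, the acidic enolic 3-OH.

Step 11
Reactants: 17 2-[3,5-bis(benzyloxy)-4-methoxyphenyl]-3,5,7-trimethoxy-8-methylchromen-4-one
Product: 18 2-(3,5-dihydroxy-4-methoxyphenyl)-5-hydroxy-3,7-dimethoxy-8-methylchromen-4-one (target)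
Conditions: BCl3 (1 M in CH2Cl2), C6HMe5, CH2Cl2, −78 to 0 °C; then H2O
Reagents that add atoms: none
Why: Lewis-acid ether cleavage: BCl3 removes the aryl benzyl ethers at low temperature with pentamethylbenzene trapping the benzyl cations, and on warming the BCl3 chelated between the C4 carbonyl and the peri 5-methoxy oxygen delivers chloride to that methyl group (chelation-controlled demethylation through a six-membered boron chelate), while the 3-, 7- and 4'-methyl ethers lack this activation and should remain.

**Compound list**

1 | 3,5-dimethoxyphenol | COc1cc(O)cc(OC)c1 | starting material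
2 | 1,3-dimethoxy-5-(methoxymethoxy)benzene | COCOc1cc(OC)cc(OC)c1 | intermediate
3 | [2,4-dimethoxy-6-(methoxymethoxy)phenyl]lithium | [Li]c1c(OCOC)cc(OC)cc1OC | intermediate
4 | 1,5-dimethoxy-3-(methoxymethoxy)-2-methylbenzene | COCOc1cc(OC)cc(OC)c1C | intermediate
5 | N-methoxy-N-methylacetamide | CC(=O)N(C)OC | starting material
6 | [4,6-dimethoxy-2-(methoxymethoxy)-3-methylphenyl]lithium | [Li]c1c(OCOC)c(C)c(OC)cc1OC | intermediate
7 | lithium 1-[4,6-dimethoxy-2-(methoxymethoxy)-3-methylphenyl]-1-[methoxy(methyl)amino]ethan-1-olate (racemic) | CC(O[Li])(N(C)OC)c1c(OCOC)c(C)c(OC)cc1OC | intermediate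
8 | 1-[4,6-dimethoxy-2-(methoxymethoxy)-3-methylphenyl]ethan-1-one | COCOc1c(C)c(OC)cc(OC)c1C(C)=O | intermediate
9 | 1-(2-hydroxy-4,6-dimethoxy-3-methylphenyl)ethan-1-one | COc1cc(OC)c(C(C)=O)c(O)c1C | intermediate
10 | methyl 3,5-dihydroxy-4-methoxybenzoate | COC(=O)c1cc(O)c(OC)c(O)c1 | starting material
11 | methyl 3,5-bis(benzyloxy)-4-methoxybenzoate | COC(=O)c1cc(OCc2ccccc2)c(OC)c(OCc2ccccc2)c1 | intermediate
12 | [3,5-bis(benzyloxy)-4-methoxyphenyl]methanol | OCc1cc(OCc2ccccc2)c(OC)c(OCc2ccccc2)c1 | intermediate
13 | 3,5-bis(benzyloxy)-4-methoxybenzaldehyde | O=Cc1cc(OCc2ccccc2)c(OC)c(OCc2ccccc2)c1 | intermediate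
14 | (E)-3-[3,5-bis(benzyloxy)-4-methoxyphenyl]-1-(2-hydroxy-4,6-dimethoxy-3-methylphenyl)prop-2-en-1-one | COc1cc(OC)c(C(=O)/C=C/c2cc(OCc3ccccc3)c(OC)c(OCc3ccccc3)c2)c(O)c1C | intermediate
15 | (2R*,3R*)-trans-2-[3,5-bis(benzyloxy)-4-methoxyphenyl]-3-hydroxy-5,7-dimethoxy-8-methyl-2,3-dihydrochromen-4-one (racemic) | COc1c(OCc2ccccc2)cc(cc1OCc1ccccc1)[C@@H]1[C@H](C(=O)c2c(OC)cc(OC)c(C)c2O1)O | intermediate
16 | 2-[3,5-bis(benzyloxy)-4-methoxyphenyl]-3-hydroxy-5,7-dimethoxy-8-methylchromen-4-one | COc1cc(OC)c2c(=O)c(O)c(-c3cc(OCc4ccccc4)c(OC)c(OCc4ccccc4)c3)oc2c1C | intermediate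
17 | 2-[3,5-bis(benzyloxy)-4-methoxyphenyl]-3,5,7-trimethoxy-8-methylchromen-4-one | COc1cc(OC)c2c(=O)c(OC)c(-c3cc(OCc4ccccc4)c(OC)c(OCc4ccccc4)c3)oc2c1C | intermediate
18 | 2-(3,5-dihydroxy-4-methoxyphenyl)-5-hydroxy-3,7-dimethoxy-8-methylchromen-4-one | COc1cc(O)c2c(=O)c(OC)c(-c3cc(O)c(OC)c(O)c3)oc2c1C | target

**Step count and risks**

Total step count: 11. Longest linear sequence: 8 steps (steps 1–4, then 8–11).

Steps most likely to fail:

1. Step 9. The closure may run 5-exo at the α-carbon and give the aurone, or the electron-rich product may be degraded by excess peroxide. Fallback from 14: heating with catalytic I2 in DMSO at about 125 °C (oxa-Michael closure and dehydrogenation) should give the flavone 2-[3,5-bis(benzyloxy)-4-methoxyphenyl]-5,7-dimethoxy-8-methylchromen-4-one F1. Dimethyldioxirane in acetone–CH2Cl2 at 0 °C should then epoxidise its C2=C3 bond to the racemic cis-fused epoxide 1a-[3,5-bis(benzyloxy)-4-methoxyphenyl]-4,6-dimethoxy-3-methyl-1a,7a-dihydro-7H-oxireno[2,3-b]chromen-7-one F2. Catalytic p-TsOH in CH2Cl2 should open F2 to the 3-hydroxyflavone, returning to the route at 16. This places the C3 oxygen after ring C is already closed, so no aurone can arise.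

2. Step 11. The non-chelated methyl ethers (3-OMe, or the 4'-OMe once its neighbours are boron-bound phenoxides) may be cleaved, or a benzyl group may transfer to the electron-rich ring A. Fallback from 17: AlCl3 in MeCN at rt should cleave only the carbonyl-chelated 5-methyl ether with the benzyl ethers still in place, giving 2-[3,5-bis(benzyloxy)-4-methoxyphenyl]-5-hydroxy-3,7-dimethoxy-8-methylchromen-4-one F3. Hydrogenolysis (H2, Pd/C, EtOAc–THF, rt) should then remove both benzyl groups under neutral conditions, returning to the route at 18.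

3. Step 3. Metalation may occur at the wrong site (between the two methoxy groups, or at the benzylic methyl), or the hindered aryllithium may enolise the Weinreb amide instead of adding to it. Fallback from 4: HCl in MeOH at 50 °C should remove the MOM group to give 3,5-dimethoxy-2-methylphenol F4. Friedel–Crafts/Fries-type ortho-acetylation with Ac2O and BF3·OEt2 at 80 °C should give the difluoroboron chelate of the ortho-hydroxy ketone, 2,2-difluoro-5,7-dimethoxy-4,8-dimethyl-1,3,2-benzodioxaborinine chelate F5. This is hydrolysed in warm aqueous ethanol, returning to the route at 9 and bypassing step 4. Acylation ortho to the free hydroxyl is driven by formation of the boron chelate, and the position between the two methoxy groups is more hindered.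

**Further compounds**

F1 | step 9 | 2-[3,5-bis(benzyloxy)-4-methoxyphenyl]-5,7-dimethoxy-8-methylchromen-4-one | COc1cc(OC)c2c(=O)cc(-c3cc(OCc4ccccc4)c(OC)c(OCc4ccccc4)c3)oc2c1C
F2 | step 9 | 1a-[3,5-bis(benzyloxy)-4-methoxyphenyl]-4,6-dimethoxy-3-methyl-1a,7a-dihydro-7H-oxireno[2,3-b]chromen-7-one (racemic, cis-fused) | COc1c(OCc2ccccc2)cc(cc1OCc1ccccc1)[C@@]12O[C@@H]1C(=O)c1c(OC)cc(OC)c(C)c1O2
F3 | step 11 | 2-[3,5-bis(benzyloxy)-4-methoxyphenyl]-5-hydroxy-3,7-dimethoxy-8-methylchromen-4-one | COc1cc(O)c2c(=O)c(OC)c(-c3cc(OCc4ccccc4)c(OC)c(OCc4ccccc4)c3)oc2c1C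
F4 | step 3 | 3,5-dimethoxy-2-methylphenol | COc1cc(O)c(C)c(OC)c1
F5 | step 3 | difluoroboron chelate of 1-(2-hydroxy-4,6-dimethoxy-3-methylphenyl)ethan-1-one | CC1=[O+][B-](F)(F)Oc2c(C)c(OC)cc(OC)c12
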